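The earlier runs and the new flask were computed from invented constants; the scatter is artificial.

A millimolar-minute of catalyst is the unit we count in, and the question is how much conversion each one buys.

| flask | substrate | reagent | free catalyst | temperature | remark | time |
|---|---|---|---|---|---|---|
| midnight | 0.20 M | 0.26 M | 0.13 mM | −5 °C | run made earlier |  |
| dusk | 0.20 M | 0.26 M | 0.30 mM | 30 °C | run made earlier |  |
| winter | 0.10 M | 0.26 M | 0.20 mM | −5 °C | run made earlier |  |
| south-west | 0.20 M | 0.260 M | 0.20 mM | 40 °C |  | 30 min |
| north-west | 0.20 M | 0.260 M | 0.20 mM | 60 °C |  | 30 min |
| north | 0.20 M | 0.260 M | 0.20 mM | 20 °C |  | 30 min |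
| north-east | 0.20 M | 0.260 M | 0.20 mM | 0 °C |  | 30 min |

| run | time / min | product / % |
|---|---|---|
| midnight | 30.0 | 4.9 |
| midnight | 60.0 | 5.7 |
| midnight | 90.0 | 6.6 |
| midnight | 150 | 11.9 |
| midnight | 180 | 13.8 |
| midnight | 240 | 17.8 |
| dusk | 2.00 | 8.4 |
| dusk | 6.00 | 23.5 |
| dusk | 10.0 | 38.5 |
| dusk | 15.0 | 52.7 |
| dusk | 25.0 | 72.2 |
| dusk | 30.0 | 80.3 |
| dusk | 40.0 | 89.4 |
| winter | 50.0 | 6.3 |
| winter | 90.0 | 15.1 |
| winter | 150 | 22.1 |
| winter | 180 | 23.2 |
| winter | 240 | 31.8 |

(scatter of a reading: 1 percentage point)



1. the flask that comes out highest in amount of product, in percent of the substrate charged, or "all alike" when all lie within 1.5 percentage points (south-west / north-west / north / north-east / all alike)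
2. product at the end, in percent of the substrate charged, south-west
3. product at the end, in percent of the substrate charged, north-west
4. product at the end, in percent of the substrate charged, north
5. product at the end, in percent of the substrate charged, north-east

The dusk run at 30.0 min gives 0.181 /mM/min for what we call the specific rate, the natural logarithm of substrate charged over substrate left, per millimolar-minute. This treats the run as pseudo-first-order in substrate, with the catalyst frozen at its charge.

Is that number steady along a run? At 6.00 min the dusk run reads 0.149 /mM/min, so it drifts by a factor of 1.21, and we accept that.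

Does it survive a change of charges? At −5 °C, the last readings give 0.006283 /mM/min for the midnight run and 0.007973 /mM/min for the winter run, a factor of 1.27 with catalyst and substrate both changed.

Then what moves it? Between midnight and dusk, where the substrate charge is the same and the catalyst is divided out, it grows by a factor of 28.8, much more than either drift, so we read that growth as the effect of temperature, and those two readings give an apparent activation energy of 64.8 kJ/mol.

Each new flask spends 6.00 mM·min. Specific rate times that spending is the depth, and in this reckoning, with the catalyst counted at its charge, conversion is one minus the exponential of minus the depth. Our depths are 0.0642 for north-east, 0.450 for north, 2.46 for south-west and 11.0 for north-west, which is the deepest. They mean 6.22%, 36.3%, 91.5% and >99.9%.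

The forecast names north-west, with 91% for south-west, 99.5% for north-west, 34% for north and 6% for north-east. Its ground is “The runs fit a rate first order in catalyst and saturating in substrate”, and it reads 60 kJ/mol where we read 64.8 kJ/mol.

The flasks give north-west as highest, with 91.1% for south-west, >99.9% for north-west, 34.8% for north and 5.78% for north-east.

    catalyst intermediate C → free catalyst + product (k = 71.0 /min, Ea = 81.0 kJ/mol)
    reagent + free catalyst ⇌ catalyst intermediate A (K = 11.0 /M, k = 280 /M/min, Ea = 44.0 kJ/mol, ΔH = 14.0 kJ/mol)
    substrate + catalyst intermediate B ⇌ catalyst intermediate C (K = 4.40 /M, k = 180 /M/min, Ea = 58.0 kJ/mol, ΔH = −13.0 kJ/mol)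
    catalyst intermediate A → released group + catalyst intermediate B (k = 620 /min, Ea = 56.0 kJ/mol)
    (constants at 20 °C)

In north-west, half of the turnover up to 30 min of the step from catalyst intermediate A to released group and catalyst intermediate B is done by 2.69 min, much sooner than the end of the run. At 30.0 min that flask holds 0% of its substrate and 23.0% of its reagent. North-east, left for 300 min, has by our reckoning a depth of 0.642, which means 47.4%, and the flask gives 48.1% of product.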